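- The leftover came first: the flask asked about, followed so far as the south run, still held 31.8% of its starting material at 12.0 h, yet its target read lower there than at 6.00 h, so target seemed to crest with much of its feed unused.

- south: starting material 18 mM; reagent in the second phase 1 equiv; protic impurity 5.4 mM; the very flask that is asked about, followed so far
- flask: starting material 18 mM; reagent in the second phase 1.00 equiv; protic impurity 5.40 mM; time 3.0 d; volume of the second phase over the first 1.0

- south (time / h: target / %, starting material / %): 1.00: 4.2, 91.4; 2.00: 8.7, 79.2; 4.00: 13.6, 62.0; 6.00: 16.5, 49.4; 12.0: 15.0, 31.8

(each reading ± 1 percentage point)

- in the second phase: reagent in the second phase; everything else is in the first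
- charges count per volume of the first phase; a concentration in a rate is the amount of a species over the volume of its own phase; every rate counts per litre of the first phase
- the earlier runs hold the two phases in the same ratio of volumes as the flask asked about

- time up to 3.0 d at which target stands highest
- the amount of target, in percent of the starting material charged, at that time

- At the highest target reading, at 6.00 h, c(target)/c(starting material) stood at 0.334, and I carried this as the crest ratio, the value of that quotient at the moment target stands highest, a selectivity factor; I assumed that one reagent both makes and destroys target, so that making and using scale together and balance at one quotient as long as that reagent carries both.
- The bound from below was the reading at 4.00 h: target was still rising, so the crest came later and its ratio exceeded 0.219.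
- The bound from above was 12.0 h, with a ratio of 0.472, but it was soft, since the fall of 1.5 percentage points stood against a scatter of 1 point.
- I tightened this by hand to a crest near 6.00 h, with target near that reading.
- The forecast put the crest at 8.4 h with 17.5%, inside my time bracket but above the highest reading, holding that past a balance point “target should only fall or level off”.
- The simulated flask crested at 6.88 h, which is 0.287 d, with 15.3% of target.

    reagent in the reaction phase ⇌ reagent in the second phase, rate k1*([reagent in the reaction phase] - [reagent in the second phase]/K1) per volume of the first phase (partition coefficient = 0.510, kL = 0.00370 min⁻¹)
    starting material + reagent in the reaction phase → target (k = 0.250 L mol⁻¹ min⁻¹)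
    reagent in the reaction phase + target → over-reacted product (k = 0.750 L mol⁻¹ min⁻¹)
    target → over-reaction product (k = 4.90 × 10⁻⁶ min⁻¹)
    reagent in the reaction phase + protic impurity → quenched reagent (k = 0.940 L mol⁻¹ min⁻¹)
    starting material ⇌ dormant form (K = 1.70, k = 0.00100 min⁻¹)

- The step from reagent in the reaction phase and target to over-reacted product holds the crest down, for the flask without it reaches 63.1% instead of 15.3%. Target is made through that same reagent, so the crest ratio applies: multiplied by the 45.9% of starting material at the crest, it gives 15.3% of target. In the neighbour flask charged with 31 mM of starting material, the ratio, itself a scattered reading, turns a crest of 16.2% into an estimate of 48.6% of starting material at that moment.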